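## Structural features

The target is a 2,6-diaryl-3,7-dioxabicyclo[3.3.0]octane. It has two tetrahydrofuran rings, ring O3 (C2–O3–C4–C5–C1) and ring O7 (C6–O7–C8–C1–C5), cis-fused through the C1–C5 bond. C2 carries a 3-hydroxy-4,5-dimethoxyphenyl group and C6 a 3,4,5-trimethoxyphenyl group, both on the convex (exo) face, so the four contiguous stereocentres C2–C1–C5–C6 are 1R,2S,5R,6S. The skeleton is twofold symmetric except for one phenolic oxygen, so a dimerisation is excluded and the two aryl groups must be brought in separately. The fragile parts are the benzylic ether bonds C2–O3 and C6–O7, each para to a methoxy group and therefore open to acid ionisation and epimerisation, and the free phenol, which is acidic, oxidisable and reactive toward diazonium ions. The real difficulty is the absolute configuration combined with exo placement of both aryl groups, because exo and endo epimers of such bicycles lie close in energy and equilibration cannot be trusted. The key step uses the fact that ring O3, with C4 raised to a carbonyl, is a γ-aryl butyrolactone whose C2-aryl and C1-oxymethyl groups are trans. This is the anti pattern of a γ-substituted allylation of an aryl aldehyde, and C5 is left as an exocyclic methylene whose terminal carbon becomes C6.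

## Logic of the disconnections

**18 from 17.** The phenolic O–H is traced back to an O–Si bond. A free phenol would couple with 12, quench the alkoxide needed for ring O7 and consume hydride. The skeleton is not simplified, but every earlier step runs on a neutral, lipophilic substrate. The forward step must be non-acidic so that the benzylic ethers are not ionised.

**17 from 15 (through 16).** The two C4–H bonds are traced back to C4=O. This links ring O3 to lactone chemistry and makes C5 the α-carbon of a carbonyl group. The forward reduction must stop at the ether level and must not ionise C2–O3 or C6–O7.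

**15 from 14.** The C6–O7 bond and the C5–H bond are cut (retro-oxa-Michael). This removes ring O7 and the stereocentres C5 and C6 and leaves a monocyclic lactone with only C1 and C2 defined, with C6 encoded in an alkene geometry. The forward closure is 5-endo, must be faster than acyl transfer to O7, and needs the (E)-alkene.

**14 from 13.** The O7–H is traced back to an O7–Si bond. O7 must be masked in 8, where a free hydroxyl cis to the ester would lactonise, and during the steps up to 13. The forward step must remove this silyl group and keep the aryl silyl ether, hence two silyl groups of different acid lability.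

**13 from 10 and 12.** The C6–aryl bond is cut. The trimethoxyphenyl half becomes a simple arene electrophile and the rest is an α-methylene lactone. The forward arylation must occur at the terminal carbon, eliminate toward C6 and not toward C1, give the (E)-isomer and spare both silyl ethers.

**12 from 11.** The C–N2 bond is traced back to C–NH2; the forward step is a diazotisation.

**10 from 2 and 8 (through 9).** The C1–C2 and O3–C4 bonds are cut. The lactone falls apart into an aromatic aldehyde and a four-carbon allylboronate that already holds C4, C5, C6, C1 and C8. One operation then returns a ring, two skeletal bonds and both stereocentres. The forward step needs anti selectivity, which the alkene geometry of 8 supplies through a chair transition state, and one aldehyde face, which a chiral acid must select.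

**8 from 5 and 6 (through 7).** The C5–C6 bond and the C1–H bond are cut. The trisubstituted alkene becomes an alkyne plus a one-carbon boron electrophile. The forward step must add hydrogen and metal syn and alkylate with retention, without leakage through the allenoate form.

**5 from 3 (through 4).** The C4–C5 bond is cut; the forward step is acylation of an acetylide.

**2 from 1.** The aryl O–Si bond is cut; the forward step is a phenol silylation.

## Other disconnections considered

**Alternative 1:** The cut goes through C1–C2 and C4–C5 of one tetrahydrofuran ring. C2–O3–C4 becomes a carbonyl ylide and C1=C5 the double bond of a γ-aryl butenolide. The labels are applied here with the trimethoxyphenyl group on C2, which the twofold symmetry of the skeleton allows.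

- Forward step: CsF removes the silyl group of the α-silyl chloromethyl ether A3, chloride leaves, and the ylide adds across the butenolide A2 to give the bicyclic lactone A1.
- In its favour: two C–C bonds, one ring and three stereocentres arise in one convergent step. The C6 aryl group of A2 should send the dipole to the opposite face, so C5 and C1 follow from C6. No catalyst development is needed. In bond economy and convergence it is better than the chosen plan.
- Against it here: the unstabilised ylide has no strong exo/endo preference, so C2 is likely to form as a mixture. Both orientations of the unsymmetrical dipole are conceivable. The absolute configuration rests on the γ-stereocentre of A2, which is acidified by the aryl group and may racemise through the 2-oxyfuran anion under basic fluoride. A2 must itself be made enantiopure. The final acidic removal of the methoxymethyl group exposes the benzylic ethers to ionisation.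
- Comparison: the lactone-to-ether reduction is the same in both plans. Alternative 1 is probably somewhat shorter. The chosen plan should be better in the security of C2 and of the absolute configuration, because it sets C1/C2 in a closed transition state and C6 from an alkene geometry.

**Alternative 2:** The cuts are C1–C5 and C6–O7. Both rings unravel to the acyclic epoxy ether A5, in which C2 already carries its aryl group, O3 and a cinnamyl group holding C4, C5 and C6.

- Forward step: Cp2TiCl (trivalent titanium, from Cp2TiCl2 and zinc) opens the oxirane to the C1 radical, which adds 5-exo-trig to C5. Iodine then lets the C8 alkoxide capture benzylic C6. The product A4 is the same compound as 17.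
- In its favour: both rings, two skeletal bonds and three stereocentres form in one pot. No carbonyl is present, so the two reduction steps of the chosen route disappear. On redox economy and step count (about five or six steps) it is clearly better. The end game from 17 to 18 is identical.
- Against it here: the C1 radical is planar, so C1, C5 and C6 are all set by substrate control from C2 alone. C1/C2 trans is likely, but C6 is set by capture of a benzylic cation or iodide and exo/endo mixtures are to be expected. Premature reduction of the C1 or C6 radical gives monocyclic or uncyclised material. The titanium reagent is stoichiometric and Lewis acidic toward the C2 benzylic ether. A single enantiomer needs A5 with defined C2, which means a separate asymmetric synthesis or kinetic resolution of an aryl vinyl carbinol.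
- Comparison: it is a radical–polar crossover with open transition states, against a closed chair and a stereospecific addition in the chosen plan. It is shorter and equal in convergence, but weaker in stereocontrol at three of the four centres.

**Alternative 3:** The cuts are C5–C6 and C1–C2, the bonds that join the aryl-bearing carbons to the bridgeheads. No ring of the target is disconnected, and C1–C5 is found in the α,β-bond of a butenolide.

- Forward step: the lithium salt of the dithiane A8 adds to the β-carbon of the menthyloxybutenolide A7 anti to the menthyloxy group. The lactone enolate is trapped in the same flask by aldehyde 2, anti to the new β-substituent, to give A6.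
- In its favour: the absolute configuration of C1 and C5 comes from an inexpensive stoichiometric auxiliary with a well-understood trans,trans bias. On reliability of absolute control this is better than a catalytic step whose enantioselectivity on this boronate class is still to be proved. Three components are joined in one operation, so convergence is equal or better. Aldehyde 2 is shared with the chosen route.
- Against it here: neither ring exists after the key step and the carbinol centre C2 is not controlled by the aldol. C6 is still a dithioketal. The route then needs dithiane removal next to electron-rich arenes, ketone reduction, reduction of lactone and menthyl acetal to a tetraol, and a double acid-mediated cyclisation through benzylic cations. C2 and C6 are thus set last, under near-thermodynamic conditions where exo and endo isomers are close in energy.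
- Comparison: it builds the C2–C1–C5–C6 chain quickly but leaves all ring C–O bonds and both benzylic centres for later. It is polar and auxiliary-controlled. In step economy it should be longer than the chosen plan, which closes ring O3 and sets C1 and C2 in the key step itself.

Key step: step 4

Assumption: tert-butyldimethyl(prop-2-yn-1-yloxy)silane 3 is taken as a catalogue compound (made from propargyl alcohol it would cost one more silylation step), and the (S)-phosphoric acid of step 4 is taken to direct attack to the Si face of 2, as expected by analogy with unsubstituted allyl pinacolboronate.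

## Route

Step 1
Reactants: 1 3-hydroxy-4,5-dimethoxybenzaldehyde
Product: 2 3,4-dimethoxy-5-(triisopropylsilyloxy)benzaldehyde
Conditions: TIPSCl, imidazole, DMF, rt
Reagents that add atoms: triisopropylsilyl chloride, CC(C)[Si](Cl)(C(C)C)C(C)C
Why: Imidazole-promoted silylation of a phenol; the bulky aryl silyl ether should withstand mild acid, the acetate buffer of step 6 and hydride, and leave only with fluoride.

Step 2
Reactants: 3 tert-butyldimethyl(prop-2-yn-1-yloxy)silane
Product: 5 methyl 4-(tert-butyldimethylsilyloxy)but-2-ynoate, via lithium acetylide 4 (not isolated)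
Conditions: n-BuLi, THF, −78 °C; ClCO2Me, −78 → 0 °C
Reagents that add atoms: methyl chloroformate, COC(=O)Cl
Why: Deprotonation of a terminal alkyne and acylation of the acetylide with a chloroformate is a standard alkynoate synthesis; low temperature and excess chloroformate should prevent double addition.

Step 3
Reactants: 5 methyl 4-(tert-butyldimethylsilyloxy)but-2-ynoate, 6 2-(iodomethyl)-4,4,5,5-tetramethyl-1,3,2-dioxaborolane
Product: 8 methyl (Z)-4-(tert-butyldimethylsilyloxy)-2-[(4,4,5,5-tetramethyl-1,3,2-dioxaborolan-2-yl)methyl]but-2-enoate, via alkenylalane 7 (not isolated)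
Conditions: i-Bu2AlH, MeCu (10 mol %, from CuI and MeLi), HMPA, THF, −50 °C; then 6, −50 → 0 °C
Reagents that add atoms: none
Why: Copper-catalysed conjugate hydroalumination puts hydride on C1 and the metal on C5 on the same side of the triple bond; the α-metallated enoate then attacks boron of 6 and the alkenyl group shifts from boron to carbon with loss of iodide and retention of geometry, so the silyloxymethyl group ends cis to the ester and trans to the CH2B carbon (future C6).

Step 4
Reactants: 2 3,4-dimethoxy-5-(triisopropylsilyloxy)benzaldehyde, 8 methyl (Z)-4-(tert-butyldimethylsilyloxy)-2-[(4,4,5,5-tetramethyl-1,3,2-dioxaborolan-2-yl)methyl]but-2-enoate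
Product: 10 (4R,5S)-4-[(tert-butyldimethylsilyloxy)methyl]-5-[3,4-dimethoxy-5-(triisopropylsilyloxy)phenyl]-3-methylenedihydrofuran-2(3H)-one, via homoallylic pinacol borate 9 (not isolated)
Conditions: (S)-3,3'-bis(2,4,6-triisopropylphenyl)-1,1'-binaphthyl-2,2'-diyl hydrogen phosphate (10 mol %), toluene, 0 °C → rt; then TsOH·H2O (10 mol %), rt
Reagents that add atoms: none
Why: The phosphoric acid should bind a dioxaborolane oxygen through P–OH (raising the Lewis acidity of boron) and the formyl C–H through P=O, and the aldehyde is then allylated through a closed six-membered chair transition state with boron on the carbonyl oxygen. C1–C2 forms between the γ-carbon of 8 and the formyl carbon while the double bond moves to C5=C6. The aryl group of 2 and the silyloxymethyl group of 8 (trans to the CH2B carbon) both sit equatorial, which gives the anti borate 9, so the alkene geometry sets C1 relative to C2. The chiral pocket of the acid selects the Si face of 2 and so sets C2 as S; a phosphoric acid is preferred to a chiral diol–SnCl4 complex because 2 is an aromatic aldehyde, the substrate class for which this acid type is best established, and its sense of induction is to be confirmed on the first batch. The borate oxygen O3 then attacks the neighbouring ester carbon C4 in a 5-exo-trig acyl substitution (completed by TsOH), releasing the methoxyboronate and closing ring O3 as the trans lactone. The closest known reaction types are the Brønsted- and Lewis-acid-catalysed allylboration–lactonisation of 2-alkoxycarbonyl allylboronates and the chiral phosphoric acid-catalysed allyl- and crotylboration of aromatic aldehydes. The step needs anti diastereoselectivity and one enantioface: the first is secured by the (Z)-geometry of 8 and by the trans lactone also being the more stable one, the second by the catalyst, helped by the very slow uncatalysed reaction of this ester-deactivated boronate.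

Step 5
Reactants: 11 3,4,5-trimethoxyaniline
Product: 12 3,4,5-trimethoxybenzenediazonium tetrafluoroborate
Conditions: NaNO2, aq HBF4, 0 °C
Reagents that add atoms: sodium nitrite, [Na+].[O-]N=O; tetrafluoroboric acid, [H+].F[B-](F)(F)F
Why: Diazotisation of an aniline; the tetrafluoroborate of an electron-rich arenediazonium ion should precipitate and keep in the cold.

Step 6
Reactants: 10 (4R,5S)-4-[(tert-butyldimethylsilyloxy)methyl]-5-[3,4-dimethoxy-5-(triisopropylsilyloxy)phenyl]-3-methylenedihydrofuran-2(3H)-one, 12 3,4,5-trimethoxybenzenediazonium tetrafluoroborate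
Product: 13 (4R,5S,E)-4-[(tert-butyldimethylsilyloxy)methyl]-5-[3,4-dimethoxy-5-(triisopropylsilyloxy)phenyl]-3-(3,4,5-trimethoxybenzylidene)dihydrofuran-2(3H)-one
Conditions: Pd2(dba)3 (2.5 mol %), NaOAc, MeCN, rt
Reagents that add atoms: none
Why: Heck–Matsuda arylation: the cationic arylpalladium species from 12 delivers its aryl group to the unsubstituted terminus C6, and syn β-hydride elimination from C6 should give the (E)-arylidene lactone (aryl anti to the carbonyl), as is usual for α-methylene-γ-butyrolactones; ligand-free conditions at room temperature with an acetate buffer should spare both silyl ethers and disfavour re-addition of palladium hydride.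

Step 7
Reactants: 13 (4R,5S,E)-4-[(tert-butyldimethylsilyloxy)methyl]-5-[3,4-dimethoxy-5-(triisopropylsilyloxy)phenyl]-3-(3,4,5-trimethoxybenzylidene)dihydrofuran-2(3H)-one
Product: 14 (4R,5S,E)-5-[3,4-dimethoxy-5-(triisopropylsilyloxy)phenyl]-4-(hydroxymethyl)-3-(3,4,5-trimethoxybenzylidene)dihydrofuran-2(3H)-one
Conditions: camphorsulfonic acid (10 mol %), MeOH–CH2Cl2, 0 °C
Reagents that add atoms: none
Why: Acid-catalysed methanolysis removes a primary alkyl tert-butyldimethylsilyl ether much faster than an aryl triisopropylsilyl ether, whose oxygen is a poor base; the conditions are too mild to ionise C2–O3.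

Step 8
Reactants: 14 (4R,5S,E)-5-[3,4-dimethoxy-5-(triisopropylsilyloxy)phenyl]-4-(hydroxymethyl)-3-(3,4,5-trimethoxybenzylidene)dihydrofuran-2(3H)-one
Product: 15 (1R,2S,5S,6S)-2-[3,4-dimethoxy-5-(triisopropylsilyloxy)phenyl]-6-(3,4,5-trimethoxyphenyl)-3,7-dioxabicyclo[3.3.0]octan-4-one
Conditions: KOt-Bu (20 mol %), THF–t-BuOH, −20 → 0 °C; AcOH
Reagents that add atoms: none
Why: Proposed new method: catalytic alkoxide formation at O7 should be followed by reversible conjugate addition to C6 of the arylidene lactone (5-endo-trig, slow but downhill because a cis-fused bicycle replaces a crowded trisubstituted alkene) and by protonation of the lactone enolate at C5 on the face that gives the cis ring fusion; the tether lets O7 reach only the C8 face of the (E)-alkene, so C6 is set stereospecifically with the aryl group exo and C5 follows from the fusion; the closest known reaction types are the base-mediated 5-endo-trig cyclisation of hydroxy-tethered vinyl sulfones to tetrahydrofurans and the reversible alkoxide addition to α-alkylidene lactones.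

Step 9
Reactants: 15 (1R,2S,5S,6S)-2-[3,4-dimethoxy-5-(triisopropylsilyloxy)phenyl]-6-(3,4,5-trimethoxyphenyl)-3,7-dioxabicyclo[3.3.0]octan-4-one
Product: 16 (1R,2S,5S,6S)-2-[3,4-dimethoxy-5-(triisopropylsilyloxy)phenyl]-6-(3,4,5-trimethoxyphenyl)-3,7-dioxabicyclo[3.3.0]octan-4-ol (both C4 epimers)
Conditions: i-Bu2AlH, CH2Cl2, −78 °C; aq potassium sodium tartrate
Reagents that add atoms: none
Why: Partial reduction of a γ-lactone to the lactol; the tetrahedral aluminium alkoxide is stable at −78 °C and collapses only on work-up, so over-reduction should not occur, and no stereocentre of the target is touched.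

Step 10
Reactants: 16 (1R,2S,5S,6S)-2-[3,4-dimethoxy-5-(triisopropylsilyloxy)phenyl]-6-(3,4,5-trimethoxyphenyl)-3,7-dioxabicyclo[3.3.0]octan-4-ol
Product: 17 (1R,2S,5R,6S)-2-[3,4-dimethoxy-5-(triisopropylsilyloxy)phenyl]-6-(3,4,5-trimethoxyphenyl)-3,7-dioxabicyclo[3.3.0]octane
Conditions: Et3SiH, BF3·OEt2, CH2Cl2, −78 → −40 °C
Reagents that add atoms: none
Why: Ionic reduction of a lactol: BF3 ionises the anomeric hydroxyl to a cyclic oxocarbenium ion at C4, which the silane reduces; at low temperature this ionisation is much easier than that of the benzylic ethers, so C2 and C6 should keep their configuration.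

Step 11
Reactants: 17 (1R,2S,5R,6S)-2-[3,4-dimethoxy-5-(triisopropylsilyloxy)phenyl]-6-(3,4,5-trimethoxyphenyl)-3,7-dioxabicyclo[3.3.0]octane
Product: 18 (1R,2S,5R,6S)-2-(3-hydroxy-4,5-dimethoxyphenyl)-6-(3,4,5-trimethoxyphenyl)-3,7-dioxabicyclo[3.3.0]octane
Conditions: Bu4NF, AcOH, THF, 0 °C → rt
Reagents that add atoms: none
Why: Fluoride cleaves the aryl silyl ether by attack at silicon; the buffered, non-acidic medium leaves both benzylic ethers untouched.

## Compound list

1 | 3-hydroxy-4,5-dimethoxybenzaldehyde | COc1cc(C=O)cc(O)c1OC | starting material
2 | 3,4-dimethoxy-5-(triisopropylsilyloxy)benzaldehyde | COc1cc(C=O)cc(O[Si](C(C)C)(C(C)C)C(C)C)c1OC | intermediate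
3 | tert-butyldimethyl(prop-2-yn-1-yloxy)silane | C#CCO[Si](C)(C)C(C)(C)C | starting material
4 | lithium 3-(tert-butyldimethylsilyloxy)prop-1-yn-1-ide | [Li]C#CCO[Si](C)(C)C(C)(C)C | intermediate (not isolated)
5 | methyl 4-(tert-butyldimethylsilyloxy)but-2-ynoate | COC(=O)C#CCO[Si](C)(C)C(C)(C)C | intermediate
6 | 2-(iodomethyl)-4,4,5,5-tetramethyl-1,3,2-dioxaborolane | ICB1OC(C)(C)C(C)(C)O1 | starting material
7 | methyl (E)-4-(tert-butyldimethylsilyloxy)-2-(diisobutylalumanyl)but-2-enoate (H and Al cis) | COC(=O)/C(=C\CO[Si](C)(C)C(C)(C)C)[Al](CC(C)C)CC(C)C | intermediate (not isolated)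
8 | methyl (Z)-4-(tert-butyldimethylsilyloxy)-2-[(4,4,5,5-tetramethyl-1,3,2-dioxaborolan-2-yl)methyl]but-2-enoate | COC(=O)/C(CB1OC(C)(C)C(C)(C)O1)=C\CO[Si](C)(C)C(C)(C)C | intermediate
9 | methyl (R)-4-(tert-butyldimethylsilyloxy)-3-{(S)-[3,4-dimethoxy-5-(triisopropylsilyloxy)phenyl][(4,4,5,5-tetramethyl-1,3,2-dioxaborolan-2-yl)oxy]methyl}-2-methylenebutanoate (anti) | COC(=O)C(=C)[C@H](CO[Si](C)(C)C(C)(C)C)[C@H](OB1OC(C)(C)C(C)(C)O1)c1cc(OC)c(OC)c(O[Si](C(C)C)(C(C)C)C(C)C)c1 | intermediate (not isolated)
10 | (4R,5S)-4-[(tert-butyldimethylsilyloxy)methyl]-5-[3,4-dimethoxy-5-(triisopropylsilyloxy)phenyl]-3-methylenedihydrofuran-2(3H)-one (trans) | COc1cc([C@H]2OC(=O)C(=C)[C@@H]2CO[Si](C)(C)C(C)(C)C)cc(O[Si](C(C)C)(C(C)C)C(C)C)c1OC | intermediate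
11 | 3,4,5-trimethoxyaniline | COc1cc(N)cc(OC)c1OC | starting material
12 | 3,4,5-trimethoxybenzenediazonium tetrafluoroborate | COc1cc([N+]#N)cc(OC)c1OC.F[B-](F)(F)F | intermediate
13 | (4R,5S,E)-4-[(tert-butyldimethylsilyloxy)methyl]-5-[3,4-dimethoxy-5-(triisopropylsilyloxy)phenyl]-3-(3,4,5-trimethoxybenzylidene)dihydrofuran-2(3H)-one | COc1cc([C@H]2OC(=O)/C(=C/c3cc(OC)c(OC)c(OC)c3)[C@@H]2CO[Si](C)(C)C(C)(C)C)cc(O[Si](C(C)C)(C(C)C)C(C)C)c1OC | intermediate
14 | (4R,5S,E)-5-[3,4-dimethoxy-5-(triisopropylsilyloxy)phenyl]-4-(hydroxymethyl)-3-(3,4,5-trimethoxybenzylidene)dihydrofuran-2(3H)-one | COc1cc([C@H]2OC(=O)/C(=C/c3cc(OC)c(OC)c(OC)c3)[C@@H]2CO)cc(O[Si](C(C)C)(C(C)C)C(C)C)c1OC | intermediate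
15 | (1R,2S,5S,6S)-2-[3,4-dimethoxy-5-(triisopropylsilyloxy)phenyl]-6-(3,4,5-trimethoxyphenyl)-3,7-dioxabicyclo[3.3.0]octan-4-one (cis-fused, both aryl groups exo) | COc1cc([C@H]2OC(=O)[C@H]3[C@@H]2CO[C@@H]3c2cc(OC)c(OC)c(OC)c2)cc(O[Si](C(C)C)(C(C)C)C(C)C)c1OC | intermediate
16 | (1R,2S,5S,6S)-2-[3,4-dimethoxy-5-(triisopropylsilyloxy)phenyl]-6-(3,4,5-trimethoxyphenyl)-3,7-dioxabicyclo[3.3.0]octan-4-ol (C4 epimers) | COc1cc([C@H]2OC(O)[C@H]3[C@@H]2CO[C@@H]3c2cc(OC)c(OC)c(OC)c2)cc(O[Si](C(C)C)(C(C)C)C(C)C)c1OC | intermediate
17 | (1R,2S,5R,6S)-2-[3,4-dimethoxy-5-(triisopropylsilyloxy)phenyl]-6-(3,4,5-trimethoxyphenyl)-3,7-dioxabicyclo[3.3.0]octane | COc1cc([C@H]2OC[C@H]3[C@@H]2CO[C@@H]3c2cc(OC)c(OC)c(OC)c2)cc(O[Si](C(C)C)(C(C)C)C(C)C)c1OC | intermediate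
18 | (1R,2S,5R,6S)-2-(3-hydroxy-4,5-dimethoxyphenyl)-6-(3,4,5-trimethoxyphenyl)-3,7-dioxabicyclo[3.3.0]octane | COc1cc([C@H]2OC[C@H]3[C@@H]2CO[C@@H]3c2cc(OC)c(OC)c(OC)c2)cc(O)c1OC | target

## Step count and least certain steps

Total step count: 11. Longest linear sequence: 9 steps (3 to 18 through steps 2, 3, 4, 6, 7, 8, 9, 10 and 11).

**Step 8 (oxa-Michael closure of ring O7).** The alkoxide may attack the lactone carbonyl C4 instead of C6. This acyl transfer moves the lactone onto O7, frees O3 and opens a path to a constitutional isomer. The closure may also be too slow (5-endo geometry, electron-rich aryl group on the acceptor), so that loss of the aryl silyl group or migration of the double bond takes over. The sp2 carbon C5 should disfavour the bridged acyl-transfer intermediate, but this is an argument and not a guarantee.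

The fallback sets out from 13 and returns at 15. Dimethyldioxirane in acetone should epoxidise the arylidene double bond to the spiro-epoxide (6S,7R)-7-[(tert-butyldimethylsilyloxy)methyl]-6-[3,4-dimethoxy-5-(triisopropylsilyloxy)phenyl]-2-(3,4,5-trimethoxyphenyl)-1,5-dioxaspiro[2.4]heptan-4-one F1 (oxirane face immaterial). SmI2 in THF–MeOH cleaves the C5–O bond next to the carbonyl, and the samarium enolate, protonated anti to the C1 substituent, should give the β-hydroxy lactone (3S,4R,5S)-4-[(tert-butyldimethylsilyloxy)methyl]-5-[3,4-dimethoxy-5-(triisopropylsilyloxy)phenyl]-3-[hydroxy(3,4,5-trimethoxyphenyl)methyl]dihydrofuran-2(3H)-one F2. Wet trifluoroacetic acid in CH2Cl2 at 0 °C then removes the alkyl silyl group and ionises the C6 carbinol to the trimethoxybenzyl cation, which O7 captures from the open face. This is the classical benzylic-cation closure of this ring system and leads to 15.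

**Step 4 (key step).** The weak chiral acid may not activate the ester-deactivated boronate enough. Warming would then be needed and facial selectivity could erode, or the sense of induction could differ from that of simple allylboronates. A stronger acid would risk ionisation at benzylic C2.

The fallback sets out from 2 and 8 and returns at 10. Sc(OTf)3 (10 mol %) in toluene at 0 °C, an established achiral catalyst for this boronate class, should give the racemic trans lactone. Preparative chromatography on a chiral stationary phase then separates 10 from its mirror image (4S,5R)-4-[(tert-butyldimethylsilyloxy)methyl]-5-[3,4-dimethoxy-5-(triisopropylsilyloxy)phenyl]-3-methylenedihydrofuran-2(3H)-one F3, which is set aside.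

**Step 3 (hydroalumination and alkylation).** The α-metallated enoate may lose its geometry through the allenoate form, or the ester may be reduced at the carbonyl. Either gives a boronate of mixed geometry and hence cis lactone in step 4.

The fallback sets out from 5 and returns at 8. Syn-hydrostannation with Bu3SnH and Pd(PPh3)4 (tin to C5) should give methyl (E)-4-(tert-butyldimethylsilyloxy)-2-(tributylstannyl)but-2-enoate F4. I2 in CH2Cl2 replaces tin by iodine with retention to give methyl (E)-4-(tert-butyldimethylsilyloxy)-2-iodobut-2-enoate F5. Negishi coupling (Pd(PPh3)4, THF) with iodo[(4,4,5,5-tetramethyl-1,3,2-dioxaborolan-2-yl)methyl]zinc F6, made from 6 and zinc dust, then gives 8 with the geometry fixed at the stannane stage.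

**Step 6 (Heck–Matsuda arylation).** β-Hydride elimination may go toward C1, or palladium hydride may re-add. Either moves the double bond into the ring and erases the C1 stereocentre. Loss of (E) geometry would in turn invert C6 in step 8.

The fallback sets out from 10 and returns at 13. Cross-metathesis of 10 with an excess of 5-ethenyl-1,2,3-trimethoxybenzene F7, using the second-generation Hoveyda–Grubbs catalyst in CH2Cl2 at 40 °C, exchanges the alkene termini and never places a metal on C5 next to the C1–H bond. The (E)-isomer is expected on thermodynamic grounds.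

**Step 10 (silane reduction of the lactol).** BF3 may ionise the benzylic C2–O3 or C6–O7 bond. This would cause epimerisation or reductive ring opening by the silane.

The fallback sets out from 15 and returns at 17. LiAlH4 in THF at 0 °C reduces the lactone to the diol (S)-[3,4-dimethoxy-5-(triisopropylsilyloxy)phenyl][(3R,4R,5S)-4-(hydroxymethyl)-5-(3,4,5-trimethoxyphenyl)tetrahydrofuran-3-yl]methanol F8. TsCl (1.1 equiv) in pyridine sulfonylates the primary hydroxyl, and the C2 hydroxyl displaces the tosylate at C4 (5-exo-tet), so the C2–O bond is never broken.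

## Further compounds

F1 | step 8 | (6S,7R)-7-[(tert-butyldimethylsilyloxy)methyl]-6-[3,4-dimethoxy-5-(triisopropylsilyloxy)phenyl]-2-(3,4,5-trimethoxyphenyl)-1,5-dioxaspiro[2.4]heptan-4-one (oxirane face not defined) | COc1cc([C@H]2OC(=O)C3(OC3c4cc(OC)c(OC)c(OC)c4)[C@@H]2CO[Si](C)(C)C(C)(C)C)cc(O[Si](C(C)C)(C(C)C)C(C)C)c1OC
F2 | step 8 | (3S,4R,5S)-4-[(tert-butyldimethylsilyloxy)methyl]-5-[3,4-dimethoxy-5-(triisopropylsilyloxy)phenyl]-3-[hydroxy(3,4,5-trimethoxyphenyl)methyl]dihydrofuran-2(3H)-one (carbinol epimers) | COc1cc([C@H]2OC(=O)[C@H](C(O)c3cc(OC)c(OC)c(OC)c3)[C@@H]2CO[Si](C)(C)C(C)(C)C)cc(O[Si](C(C)C)(C(C)C)C(C)C)c1OC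
F3 | step 4 | (4S,5R)-4-[(tert-butyldimethylsilyloxy)methyl]-5-[3,4-dimethoxy-5-(triisopropylsilyloxy)phenyl]-3-methylenedihydrofuran-2(3H)-one | COc1cc([C@@H]2OC(=O)C(=C)[C@H]2CO[Si](C)(C)C(C)(C)C)cc(O[Si](C(C)C)(C(C)C)C(C)C)c1OC
F4 | step 3 | methyl (E)-4-(tert-butyldimethylsilyloxy)-2-(tributylstannyl)but-2-enoate | COC(=O)/C(=C\CO[Si](C)(C)C(C)(C)C)[Sn](CCCC)(CCCC)CCCC
F5 | step 3 | methyl (E)-4-(tert-butyldimethylsilyloxy)-2-iodobut-2-enoate | COC(=O)/C(I)=C\CO[Si](C)(C)C(C)(C)C
F6 | step 3 | iodo[(4,4,5,5-tetramethyl-1,3,2-dioxaborolan-2-yl)methyl]zinc | I[Zn]CB1OC(C)(C)C(C)(C)O1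
F7 | step 6 | 5-ethenyl-1,2,3-trimethoxybenzene | COc1cc(C=C)cc(OC)c1OC
F8 | step 10 | (S)-[3,4-dimethoxy-5-(triisopropylsilyloxy)phenyl][(3R,4R,5S)-4-(hydroxymethyl)-5-(3,4,5-trimethoxyphenyl)tetrahydrofuran-3-yl]methanol | OC[C@@H]1[C@@H](c2cc(OC)c(OC)c(OC)c2)OC[C@@H]1[C@H](O)c3cc(OC)c(OC)c(O[Si](C(C)C)(C(C)C)C(C)C)c3
A1 | alternative 1 | 2-(3,4,5-trimethoxyphenyl)-6-[3,4-dimethoxy-5-(methoxymethoxy)phenyl]-3,7-dioxabicyclo[3.3.0]octan-8-one (both aryl groups exo, configuration as in 18) | COc1cc([C@H]2OC[C@H]3[C@@H]2C(=O)O[C@@H]3c4cc(OCOC)c(OC)c(OC)c4)cc(OC)c1OC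
A2 | alternative 1 | (S)-5-[3,4-dimethoxy-5-(methoxymethoxy)phenyl]furan-2(5H)-one | O=C1C=C[C@H](O1)c2cc(OCOC)c(OC)c(OC)c2
A3 | alternative 1 | [(chloromethoxy)(3,4,5-trimethoxyphenyl)methyl]trimethylsilane (racemic) | COc1cc(C(OCCl)[Si](C)(C)C)cc(OC)c1OC
A4 | alternative 2 | (1R,2S,5R,6S)-2-[3,4-dimethoxy-5-(triisopropylsilyloxy)phenyl]-6-(3,4,5-trimethoxyphenyl)-3,7-dioxabicyclo[3.3.0]octane (identical with 17) | COc1cc([C@H]2OC[C@H]3[C@@H]2CO[C@@H]3c4cc(OC)c(OC)c(OC)c4)cc(O[Si](C(C)C)(C(C)C)C(C)C)c1OC
A5 | alternative 2 | 2-{(R)-[3,4-dimethoxy-5-(triisopropylsilyloxy)phenyl][(E)-3-(3,4,5-trimethoxyphenyl)prop-2-en-1-yloxy]methyl}oxirane (oxirane carbon not defined) | COc1cc([C@@H](OC/C=C/c2cc(OC)c(OC)c(OC)c2)C3CO3)cc(O[Si](C(C)C)(C(C)C)C(C)C)c1OC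
A6 | alternative 3 | trans,trans γ-menthyloxy-γ-butyrolactone with the 2-(3,4,5-trimethoxyphenyl)-1,3-dithian-2-yl group on the β-carbon and the [3,4-dimethoxy-5-(triisopropylsilyloxy)phenyl](hydroxy)methyl group on the α-carbon | CC(C)[C@@H]1CC[C@@H](C)C[C@H]1O[C@H]2[C@H](C3(c4cc(OC)c(OC)c(OC)c4)SCCCS3)[C@@H]([C@H](O)c3cc(O[Si](C(C)C)(C(C)C)C(C)C)c(OC)c(OC)c3)C(=O)O2
A7 | alternative 3 | (5R)-5-[(1R,2S,5R)-menthyloxy]furan-2(5H)-one | CC(C)[C@@H]1CC[C@@H](C)C[C@H]1O[C@H]2C=CC(=O)O2
A8 | alternative 3 | 2-(3,4,5-trimethoxyphenyl)-1,3-dithiane | COc1cc(C2SCCCS2)cc(OC)c1OC
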